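**Retrosynthetic overview**
1. Target 20 ⇐ catalyst-controlled dioxirane epoxidation of the 1(10) Z-alkene of macrocycle 19 (second oxirane, formed last).
2. 19 ⇐ ring-closing metathesis at C1=C10 of seco-diene 18 (ten-membered carbocycle, third ring).
3. 18 ⇐ Nozaki–Hiyama–Kishi coupling with lactonisation at C6–C7 between cis-epoxy aldehyde 7 and β-bromo enoate 15 (butenolide, second ring).
4. 15 ⇐ asymmetric carbonyl–ene reaction of aldehyde 11 with isobutene (C8–C9 bond, C8 stereocentre); 11 ⇐ ynoate 8 by IBr addition and Stille coupling.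
5. 7 ⇐ Shi epoxidation of the achiral Z-allylic alcohol 5 (first oxirane, first stereocentres); 5 ⇐ but-2-yn-1-ol.

Assumption: positions are given in germacrane numbering (C1–C15; lactone on O–C6, tiglate on O–C8, acetate on O–C13), (tributylstannyl)methyl acetate is made beforehand from commercial (tributylstannyl)methanol and counts as a reagent, and the two antipodal fructose-derived ketones and the chiral acid are catalysts made or bought separately.

**Step 1**
Reactants: 1 but-2-yn-1-ol
Product: 3 (2Z)-3-iodobut-2-en-1-ol, via cyclic alkenylalanate 2 (not isolated)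
Conditions: NaAlH2(OCH2CH2OCH3)2, Et2O, 0 °C to rt; then I2, THF, −78 to 0 °C
Reagents that add atoms: iodine, II
Why: Hydroxyl-directed trans-hydroalumination puts aluminium on C3 inside a five-membered alkoxy-alanate, so iodinolysis with retention gives only the Z vinyl iodide (alkyne hydroalumination–iodination).

**Step 2**
Reactants: 3 (2Z)-3-iodobut-2-en-1-ol; 4 but-3-en-1-ylzinc bromide
Product: 5 (2Z)-3-methylhepta-2,6-dien-1-ol
Conditions: Pd(PPh3)4 (3 mol%), THF, rt to 45 °C (2.2 equiv of 4)
Reagents that add atoms: none
Why: Negishi sp2–sp3 cross-coupling goes with retention of alkene geometry and gives the achiral Z-trisubstituted allylic alcohol whose alkene becomes the cis C4–C5 epoxide.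

**Step 3**
Reactants: 5 (2Z)-3-methylhepta-2,6-dien-1-ol
Product: 6 [(2R,3S)-3-(but-3-en-1-yl)-3-methyloxiran-2-yl]methanol
Conditions: D-fructose-derived Shi ketone (30 mol%), KHSO5 (as 2KHSO5·KHSO4·K2SO4), K2CO3, Bu4NHSO4 (cat.), MeCN/CH2(OMe)2/aq. Na2B4O7 buffer, 0 °C
Reagents that add atoms: potassium peroxymonosulfate, [K+].[O-]S(=O)(=O)OO
Why: Shi asymmetric epoxidation: the chiral dioxirane attacks the only electron-rich trisubstituted alkene through the spiro transition state with the vinylic H in the crowded quadrant, and this stereospecific syn oxygen transfer sets C4 (S) and C5 (R) as the cis epoxide while the terminal vinyl group stays untouched.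

**Step 4**
Reactants: 6 [(2R,3S)-3-(but-3-en-1-yl)-3-methyloxiran-2-yl]methanol
Product: 7 (2S,3S)-3-(but-3-en-1-yl)-3-methyloxirane-2-carbaldehyde
Conditions: Dess–Martin periodinane, NaHCO3, CH2Cl2, 0 °C to rt; used crude
Reagents that add atoms: none
Why: Buffered Dess–Martin oxidation gives the epoxy aldehyde without opening the epoxide, and the aldehyde α-carbon is an oxirane carbon that does not epimerise (the descriptor at that carbon changes from R to S only because CHO outranks the ring carbon).

**Step 5**
Reactants: 8 methyl 4-hydroxybut-2-ynoate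
Product: 9 methyl (2E)-3-bromo-4-hydroxy-2-iodobut-2-enoate
Conditions: IBr (1.05 equiv), CH2Cl2, −20 °C to rt, dark
Reagents that add atoms: iodine monobromide, BrI
Why: Electrophilic anti-addition of IBr to the ynoate: the iodonium ion is opened by bromide at the carbon remote from the ester, giving I on C2 and Br on C3 trans to each other (Br cis to CO2Me), and any syn adduct lactonises and is removed on chromatography.

**Step 6**
Reactants: 9 methyl (2E)-3-bromo-4-hydroxy-2-iodobut-2-enoate
Product: 10 methyl (2Z)-2-(acetoxymethyl)-3-bromo-4-hydroxybut-2-enoate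
Conditions: (tributylstannyl)methyl acetate (1.1 equiv), Pd2(dba)3 (2.5 mol%), AsPh3 (10 mol%), CuI (10 mol%), NMP, 40 °C
Reagents that add atoms: (tributylstannyl)methyl acetate, CCCC[Sn](CCCC)(CCCC)COC(C)=O
Why: Stille cross-coupling: zerovalent palladium inserts into the weaker C–I bond well before the C–Br bond at 40 °C, the α-oxygenated CH2 group is the one transferred from tin, and alkene geometry is retained.

**Step 7**
Reactants: 10 methyl (2Z)-2-(acetoxymethyl)-3-bromo-4-hydroxybut-2-enoate
Product: 11 methyl (2Z)-2-(acetoxymethyl)-3-bromo-4-oxobut-2-enoate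
Conditions: Dess–Martin periodinane, CH2Cl2, rt
Reagents that add atoms: none
Why: Dess–Martin oxidation of the primary allylic alcohol gives the electron-poor enal without touching the vinyl bromide or the acetate.

**Step 8**
Reactants: 11 methyl (2Z)-2-(acetoxymethyl)-3-bromo-4-oxobut-2-enoate; 12 2-methylpropene
Product: 13 methyl (2Z,4R)-2-(acetoxymethyl)-3-bromo-4-hydroxy-6-methylhepta-2,6-dienoate
Conditions: 12 (5 equiv, condensed), (S,S)-configured imidodiphosphorimidate (IDPi) Brønsted acid (2 mol%), CH2Cl2, −60 °C
Reagents that add atoms: none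
Why: Proposed new method: an intermolecular, Brønsted-acid-catalysed asymmetric carbonyl–ene reaction of a vinylogous glyoxylate (4-oxo-enoate) with gaseous isobutene, in which the aldehyde is hydrogen-bonded and partly protonated inside the confined chiral anion and isobutene adds through a concerted, asynchronous six-membered ene transition state (C8–C9 bond formation with transfer of an allylic methyl H to oxygen) to give only the 2-methylallyl carbinol and to set C8 (R) under catalyst control (the antipodal acid is used if a test run shows the opposite sense), while low temperature and the non-nucleophilic counter-anion hold back cationic oligomerisation of isobutene; the closest known reaction types are the Lewis-acid-catalysed asymmetric glyoxylate–ene reaction of 1,1-disubstituted alkenes and confined-acid-catalysed carbonyl–ene cyclisations.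

**Step 9**
Reactants: 13 methyl (2Z,4R)-2-(acetoxymethyl)-3-bromo-4-hydroxy-6-methylhepta-2,6-dienoate; 14 (2E)-2-methylbut-2-enoyl chloride (tigloyl chloride)
Product: 15 methyl (2Z,4R)-2-(acetoxymethyl)-3-bromo-6-methyl-4-{[(2E)-2-methylbut-2-enoyl]oxy}hepta-2,6-dienoate
Conditions: pyridine, DMAP (cat.), CH2Cl2, 0 °C to rt
Reagents that add atoms: none
Why: DMAP-catalysed acylation of the secondary alcohol with the acid chloride installs the tiglate early; the E acyl group is the thermodynamically stable isomer, so its geometry is not at risk.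

**Step 10**
Reactants: 7 (2S,3S)-3-(but-3-en-1-yl)-3-methyloxirane-2-carbaldehyde; 15 methyl (2Z,4R)-2-(acetoxymethyl)-3-bromo-6-methyl-4-{[(2E)-2-methylbut-2-enoyl]oxy}hepta-2,6-dienoate
Product: 18 (1R)-1-{(2R)-4-(acetoxymethyl)-2-[(2R,3S)-3-(but-3-en-1-yl)-3-methyloxiran-2-yl]-5-oxo-2,5-dihydrofuran-3-yl}-3-methylbut-3-en-1-yl (2E)-2-methylbut-2-enoate, via alkenylchromium dichloride 16 (not isolated), via chromium alkoxide 17 (not isolated)
Conditions: CrCl2 (4 equiv), NiCl2 (2 mol%), DMSO/THF, rt; aq. NH4Cl work-up
Reagents that add atoms: none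
Why: Nozaki–Hiyama–Kishi reaction: zerovalent nickel inserts into the ester-activated β C–Br bond, transmetalation gives the alkenyl trivalent chromium species with retention, this adds to the cis-epoxy aldehyde in the Felkin–Anh sense (epoxide C–O anti to the nucleophile) to set C6 (R), and the alkoxide, cis to CO2Me, closes the butenolide with loss of methanol; the minor C6 epimer is removed by chromatography.

**Step 11**
Reactants: 18 seco-diene butenolide (name as in step 10)
Product: 19 (1(10)Z,4S,5R,6R,8R)-13-acetoxy-4,5-epoxy-8-[(2E)-2-methylbut-2-enoyloxy]germacra-1(10),7(11)-dien-12,6-olide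
Conditions: second-generation Hoveyda–Grubbs catalyst (10 mol%, in portions), toluene (1 mM), 80 °C, argon sparge
Reagents that add atoms: none
Why: Ring-closing metathesis of the monosubstituted and the 1,1-disubstituted alkene at high dilution closes the ten-membered ring; the cis-epoxide and the butenolide pre-bend the chain, the Z trisubstituted alkene is expected to be favoured in this ring (any E isomer is separated), and the tiglate and butenolide alkenes are too electron-poor and hindered to take part.

**Step 12**
Reactants: 19 macrocyclic diene lactone (name as in step 11)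
Product: 20 (1S,4S,5R,6R,8R,10R)-13-acetoxy-1,10:4,5-diepoxy-8-[(2E)-2-methylbut-2-enoyloxy]germacr-7(11)-en-12,6-olide (target)
Conditions: L-fructose-derived ent-Shi ketone (50 mol%), KHSO5 (as 2KHSO5·KHSO4·K2SO4), K2CO3, Bu4NHSO4 (cat.), MeCN/CH2(OMe)2/aq. Na2B4O7 buffer (pH about 9.5–10), −5 °C
Reagents that add atoms: potassium peroxymonosulfate, [K+].[O-]S(=O)(=O)OO
Why: Shi epoxidation with the enantiomeric ketone: only the electron-rich 1(10) alkene reacts, and the same spiro transition-state model that gave (4S,5R) in step 3 predicts that the antipodal dioxirane delivers oxygen to the opposite face of this Z alkene, setting C1 (S) and C10 (R) by stereospecific syn addition.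

**Compound list**
1 | but-2-yn-1-ol | CC#CCO | starting material
2 | sodium 2,2-bis(2-methoxyethoxy)-3-methyl-2,5-dihydro-1,2-oxaluminol-2-uide (cyclic alkenylalanate) | [Na+].CC1=CCO[Al-]1(OCCOC)OCCOC | intermediate (not isolated)
3 | (2Z)-3-iodobut-2-en-1-ol | OC/C=C(/C)I | intermediate
4 | but-3-en-1-ylzinc bromide | C=CCC[Zn]Br | starting material
5 | (2Z)-3-methylhepta-2,6-dien-1-ol | OC/C=C(/C)CCC=C | intermediate
6 | [(2R,3S)-3-(but-3-en-1-yl)-3-methyloxiran-2-yl]methanol | OC[C@H]1O[C@@]1(C)CCC=C | intermediate
7 | (2S,3S)-3-(but-3-en-1-yl)-3-methyloxirane-2-carbaldehyde | O=C[C@H]1O[C@@]1(C)CCC=C | intermediate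
8 | methyl 4-hydroxybut-2-ynoate | COC(=O)C#CCO | starting material
9 | methyl (2E)-3-bromo-4-hydroxy-2-iodobut-2-enoate | COC(=O)/C(I)=C(\Br)CO | intermediate
10 | methyl (2Z)-2-(acetoxymethyl)-3-bromo-4-hydroxybut-2-enoate | COC(=O)/C(COC(C)=O)=C(\Br)CO | intermediate
11 | methyl (2Z)-2-(acetoxymethyl)-3-bromo-4-oxobut-2-enoate | COC(=O)/C(COC(C)=O)=C(\Br)C=O | intermediate
12 | 2-methylpropene (isobutene) | CC(C)=C | starting material
13 | methyl (2Z,4R)-2-(acetoxymethyl)-3-bromo-4-hydroxy-6-methylhepta-2,6-dienoate | COC(=O)/C(COC(C)=O)=C(\Br)[C@H](O)CC(C)=C | intermediate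
14 | (2E)-2-methylbut-2-enoyl chloride (tigloyl chloride) | C/C=C(\C)C(Cl)=O | starting material
15 | methyl (2Z,4R)-2-(acetoxymethyl)-3-bromo-6-methyl-4-{[(2E)-2-methylbut-2-enoyl]oxy}hepta-2,6-dienoate | COC(=O)/C(COC(C)=O)=C(\Br)[C@H](OC(=O)/C(C)=C/C)CC(C)=C | intermediate
16 | alkenylchromium dichloride: 15 with CrCl2 in place of Br, chromium cis to CO2Me | COC(=O)/C(COC(C)=O)=C(\[Cr](Cl)Cl)[C@H](OC(=O)/C(C)=C/C)CC(C)=C | intermediate (not isolated)
17 | dichlorochromium alkoxide of the (6R) Felkin adduct of 16 and 7 (open hydroxy ester, O–C6 cis to CO2Me) | COC(=O)/C(COC(C)=O)=C(\[C@@H](O[Cr](Cl)Cl)[C@H]1O[C@@]1(C)CCC=C)[C@H](OC(=O)/C(C)=C/C)CC(C)=C | intermediate (not isolated)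
18 | (1R)-1-{(2R)-4-(acetoxymethyl)-2-[(2R,3S)-3-(but-3-en-1-yl)-3-methyloxiran-2-yl]-5-oxo-2,5-dihydrofuran-3-yl}-3-methylbut-3-en-1-yl (2E)-2-methylbut-2-enoate | C/C=C(\C)C(=O)O[C@H](CC(C)=C)C1=C(COC(C)=O)C(=O)O[C@H]1[C@H]1O[C@@]1(C)CCC=C | intermediate
19 | (1(10)Z,4S,5R,6R,8R)-13-acetoxy-4,5-epoxy-8-[(2E)-2-methylbut-2-enoyloxy]germacra-1(10),7(11)-dien-12,6-olide | C/C=C(\C)C(=O)O[C@@H]1C/C(C)=C\CC[C@]2(C)O[C@@H]2[C@@H]2OC(=O)C(COC(C)=O)=C21 | intermediate
20 | (1S,4S,5R,6R,8R,10R)-13-acetoxy-1,10:4,5-diepoxy-8-[(2E)-2-methylbut-2-enoyloxy]germacr-7(11)-en-12,6-olide (CNP0251711.3) | C/C=C(\C)C(=O)O[C@@H]1C[C@@]2(C)O[C@H]2CC[C@]2(C)O[C@@H]2[C@@H]2OC(=O)C(COC(C)=O)=C21 | target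

**Totals**
Total step count: 12. Longest linear sequence: 8 steps (8 → 9 → 10 → 11 → 13 → 15 → 18 → 19 → 20); the other branch (1 → 7) is 4 steps before the convergence in step 10.

**Three steps most likely to fail**

Step 8 (the new carbonyl–ene reaction; risks are isobutene oligomerisation, low conversion of a hindered enal, or low ee). The fallback uses known chemistry. It sets out from 11 and comes back at 13. Aldehyde 11 is allylated with 4,4,5,5-tetramethyl-2-(2-methylallyl)-1,3,2-dioxaborolane under (R)-TRIP phosphoric acid catalysis (5 mol%, toluene, −30 °C). This passes through a closed chair transition state in which the acid activates the boronate, and it gives the pinacol borate ester of 13 F1. Aqueous work-up hydrolyses it to 13, and the route continues at step 9.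

Step 11 (ring-closing metathesis to a ten-membered carbocycle with a trisubstituted alkene; risks are dimerisation and E/Z mixtures).

Step 12 (face selectivity of the last epoxidation; the ring may impose its own bias against the catalyst, and the basic medium may touch the acetate). The fallback sets out from 19 and comes back at 20. If electrophiles attack the 1(10) alkene from the face that leads to the 1,10-epimeric epoxide, that bias is used in the opposite sense. NBS in aqueous DME at 0 °C forms the bromonium ion on that face and water opens it anti at the tertiary C10, giving the (1R,10R)-bromohydrin F2. Ag2O in CH2Cl2 then closes the epoxide by displacement of bromide with inversion at C1, which gives 20 under neutral conditions.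

**Further compounds**
F1 | step 8 | methyl (2Z,4R)-2-(acetoxymethyl)-3-bromo-6-methyl-4-[(4,4,5,5-tetramethyl-1,3,2-dioxaborolan-2-yl)oxy]hepta-2,6-dienoate (pinacol borate ester of 13) | COC(=O)/C(COC(C)=O)=C(\Br)[C@H](OB1OC(C)(C)C(C)(C)O1)CC(C)=C
F2 | step 12 | (1R,4S,5R,6R,8R,10R)-13-acetoxy-1-bromo-4,5-epoxy-10-hydroxy-8-[(2E)-2-methylbut-2-enoyloxy]germacr-7(11)-en-12,6-olide (bromohydrin) | C/C=C(\C)C(=O)O[C@@H]1C[C@@](C)(O)[C@H](Br)CC[C@]2(C)O[C@@H]2[C@@H]2OC(=O)C(COC(C)=O)=C21
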